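Everything rests on C4' of the pyran ring being a 2-hydroxybenzylic carbon (eudesmane numbering for the decalin, primes for the chromene): cutting O1'–C2' and C3'–C4' leaves an ortho-quinone methide (O1', C8a', C4a', C4') and an acetophenone enol unit. The key step protonates the exocyclic styrene carbon C1 of a 2-alkenylphenol, traps the resulting ortho-quinone methide with the enol silane and eliminates silanol: one operation closes the pyran ring and sets both C1 and C4', steered by the quaternary C10 next to C1. The alkenylphenol, flat at both centres, comes from (−)-β-elemene, whose ring B already carries C5, C7 and C10, by an allyl cation–olefin closure of ring A.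

Key step: step 9

Numbering: C1 carries the chromenyl group, C4 the tertiary alcohol, C5/C10 are the ring fusion, C7 carries the isopropenyl group; ring A = C1–C5, C10; ring B = C5–C10.
Assumption: commercial (−)-β-elemene is the (1S,2S,4R) enantiomer, whose three stereocentres become C10, C5 and C7 of the target; the alkene geometry drawn for 11 and 12 (aryl anti to C10) is the expected one but is erased in step 9.

Step 1
Reactants: 1 1,2,3,5-tetramethoxybenzene
Product: 2 2,3,4,6-tetramethoxybenzaldehyde
Conditions: POCl3, DMF, 0 → 70 °C; then H2O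
Reagents that add atoms: N,N-dimethylformamide CN(C)C=O; water O
Why: Vilsmeier–Haack formylation of the symmetric, highly activated arene can only occur at its two equivalent free positions, so a single aldehyde should result.

Step 2
Reactants: 2 2,3,4,6-tetramethoxybenzaldehyde
Product: 3 2-hydroxy-3,4,6-trimethoxybenzaldehyde
Conditions: BCl3 (1.1 equiv), CH2Cl2, −78 → 0 °C; then H2O
Reagents that add atoms: none
Why: Chelation-assisted Lewis-acid ether cleavage ortho to the formyl group should remove the methyl of the 2-methoxy group, which is wedged between CHO and the 3-methoxy group and is therefore the more basic and more strained of the two ortho ethers.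

Step 3
Reactants: 3 2-hydroxy-3,4,6-trimethoxybenzaldehyde
Product: 4 2-(allyloxy)-3,4,6-trimethoxybenzaldehyde
Conditions: allyl bromide, K2CO3, DMF, 50 °C
Reagents that add atoms: allyl bromide C=CCBr
Why: Williamson etherification masks the phenol as an ether that survives organolithium and aqueous acid and is later removed by zerovalent palladium.

Step 4
Reactants: 5 (−)-β-elemene
Product: 6 1-[(1R,2S,4R)-1-methyl-2,4-di(prop-1-en-2-yl)cyclohexyl]ethan-1-one
Conditions: PdCl2 (10 mol%), CuCl (20 mol%), O2 (1 atm), DMA–H2O 7:1, rt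
Reagents that add atoms: water O
Why: Tsuji–Wacker oxidation by divalent palladium attacks only the monosubstituted vinyl group (the 1,1-disubstituted isopropenyl groups are inert) and should give the Markovnikov methyl ketone without touching a stereocentre.

Step 5
Reactants: 6 1-[(1R,2S,4R)-1-methyl-2,4-di(prop-1-en-2-yl)cyclohexyl]ethan-1-one
Product: 7 (E)-2,4,6-triisopropylbenzenesulfonylhydrazone of 6
Conditions: 2,4,6-(i-Pr)3C6H2SO2NHNH2, HCl (cat.), THF, rt
Reagents that add atoms: 2,4,6-triisopropylbenzenesulfonohydrazide CC(C)c1cc(C(C)C)c(S(=O)(=O)NN)c(C(C)C)c1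
Why: Acid-catalysed hydrazone condensation places the sulfonamide anti to the quaternary carbon and syn to the methyl group, the only enolisable position, as the Shapiro reaction requires.

Step 6
Reactants: 7 (E)-2,4,6-triisopropylbenzenesulfonylhydrazone of 6; 4 2-(allyloxy)-3,4,6-trimethoxybenzaldehyde
Product: 9 1-[2-(allyloxy)-3,4,6-trimethoxyphenyl]-2-[(1R,2S,4R)-1-methyl-2,4-di(prop-1-en-2-yl)cyclohexyl]prop-2-en-1-ol (both carbinol epimers), via vinyllithium 8 (not isolated)
Conditions: n-BuLi (2.1 equiv), THF, −78 → 0 °C; then 4, −78 °C; aq. NH4Cl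
Reagents that add atoms: none
Why: Shapiro reaction (dianion at the methyl group, loss of sulfinate and N2) gives the 1-substituted vinyllithium, whose 1,2-addition to the aldehyde forms the C1–C4' bond; the new carbinol centre forms as a mixture that step 7 erases.

Step 7
Reactants: 9 1-[2-(allyloxy)-3,4,6-trimethoxyphenyl]-2-[(1R,2S,4R)-1-methyl-2,4-di(prop-1-en-2-yl)cyclohexyl]prop-2-en-1-ol
Product: 11 (E)-1-[2-(allyloxy)-3,4,6-trimethoxybenzylidene]eudesm-11-en-4α-ol, via allyl cation 10 (not isolated)
Conditions: CSA (10 mol%), THF–H2O 3:1, 0 → 40 °C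
Reagents that add atoms: water O
Why: Ionisation of the doubly activated (allylic and trioxygenated benzylic) alcohol gives an allyl cation whose CH2 terminus (C2) is attacked by the CH2 (C3) of the neighbouring equatorial isopropenyl group in a chair transition state (allyl-cation-initiated cation–olefin cyclization; the trans-diequatorial C5/C10 substituents dictate the trans-decalin), while water captures the tertiary C4 centre equatorially from the α face, anti to the axial C10 methyl, to set 4α-OH; the allyl ether keeps the phenol oxygen from closing a 2H-chromene.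

Step 8
Reactants: 11 (E)-1-[2-(allyloxy)-3,4,6-trimethoxybenzylidene]eudesm-11-en-4α-ol
Product: 12 (E)-1-(2-hydroxy-3,4,6-trimethoxybenzylidene)eudesm-11-en-4α-ol
Conditions: Pd(PPh3)4 (5 mol%), morpholine, THF, rt
Reagents that add atoms: none
Why: Tsuji–Trost deallylation: zerovalent palladium ionises the aryl allyl ether and morpholine takes up the allyl fragment, leaving the alkenes and the tertiary alcohol untouched.

Step 9
Reactants: 12 (E)-1-(2-hydroxy-3,4,6-trimethoxybenzylidene)eudesm-11-en-4α-ol; 13 1-phenyl-1-(trimethylsiloxy)ethene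
Product: 16 (4'R)-5,7,8-trimethoxy-2-phenyl-4-[(1S,4R,5R,7R,10S)-4-hydroxyeudesm-11-en-1-yl]-4H-chromene (target), via ortho-quinone methide 14 (not isolated), via siloxychroman 15 (not isolated)
Conditions: 13 (3 equiv), (PhO)2P(O)OH (10 mol%), 4 Å MS, CH2Cl2, −20 → 40 °C
Reagents that add atoms: none
Why: The phosphoric acid protonates 12 at C1, axially from the α face anti to the axial C10 methyl (also the thermodynamic outcome, an equatorial C1–C4' bond, and reversible, so a wrong C1 epimer can return to 12), and so unmasks the ortho-quinone methide 14, which reacts as its O-protonated form. The CH2 terminus of 13 then bonds to C4' and the phenol oxygen to the siloxy-bearing carbon, a formal inverse-electron-demand oxa-[4+2] closure of the pyran ring through the C3'–C4' and O1'–C2' bonds (concerted, or Mukaiyama–Michael addition followed by 6-exo-trig capture of the oxocarbenium ion) that gives 15, from which the acid expels trimethylsilanol to leave the C2'=C3' enol ether. The closest known reaction type is the Brønsted-acid-catalysed conversion of 2-alkenylphenols into ortho-quinone methides with trapping by enol ethers or enol silanes. C1 is controlled by the ring (axial protonation anti to the C10 methyl); C4' is controlled by allylic 1,3-strain in 14, whose C1–H eclipses the C4'=C4a' bond so that C10 and C2 shield opposite faces and 13 adds anti to the quaternary C10, which corresponds to (4'R). The step needs C-protonation at C1 and not at C4' (secured by the ortho-hydroxy and ortho/para-methoxy donors that stabilise charge at C4'), addition of the nucleophilic carbon of 13 to C4' only (the sole electrophilic carbon of 14), and survival of the tertiary alcohol and the isopropenyl group (weak acid, low temperature, sieves).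

Compound list
1 | 1,2,3,5-tetramethoxybenzene | COc1cc(OC)c(OC)c(OC)c1 | starting material
2 | 2,3,4,6-tetramethoxybenzaldehyde | COc1cc(OC)c(C=O)c(OC)c1OC | intermediate
3 | 2-hydroxy-3,4,6-trimethoxybenzaldehyde | COc1cc(OC)c(C=O)c(O)c1OC | intermediate
4 | 2-(allyloxy)-3,4,6-trimethoxybenzaldehyde | COc1cc(OC)c(C=O)c(OCC=C)c1OC | intermediate
5 | (−)-β-elemene, (1S,2S,4R)-1-ethenyl-1-methyl-2,4-di(prop-1-en-2-yl)cyclohexane | C=C(C)[C@@H]1CC[C@@](C)(C=C)[C@@H](C1)C(C)=C | starting material
6 | 1-[(1R,2S,4R)-1-methyl-2,4-di(prop-1-en-2-yl)cyclohexyl]ethan-1-one (vinyl group of 5 turned into acetyl, ring stereocentres unchanged) | C=C(C)[C@@H]1CC[C@@](C)(C(C)=O)[C@@H](C1)C(C)=C | intermediate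
7 | (E)-2,4,6-triisopropylbenzenesulfonylhydrazone of 6 (sulfonamide anti to the quaternary carbon) | C=C(C)[C@@H]1CC[C@@](C)(/C(C)=N/NS(=O)(=O)c2c(C(C)C)cc(C(C)C)cc2C(C)C)[C@@H](C1)C(C)=C | intermediate
8 | 1-[(1R,2S,4R)-1-methyl-2,4-di(prop-1-en-2-yl)cyclohexyl]ethenyllithium | C=C(C)[C@@H]1CC[C@@](C)(C([Li])=C)[C@@H](C1)C(C)=C | intermediate
9 | 1-[2-(allyloxy)-3,4,6-trimethoxyphenyl]-2-[(1R,2S,4R)-1-methyl-2,4-di(prop-1-en-2-yl)cyclohexyl]prop-2-en-1-ol, both carbinol epimers | C=C(C)[C@@H]1CC[C@@](C)(C(=C)C(O)c2c(OCC=C)c(OC)c(OC)cc2OC)[C@@H](C1)C(C)=C | intermediate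
10 | 1-[2-(allyloxy)-3,4,6-trimethoxyphenyl]-2-[(1R,2S,4R)-1-methyl-2,4-di(prop-1-en-2-yl)cyclohexyl]allyl cation | C=C(C)[C@@H]1CC[C@@](C)(C(=C)[CH+]c2c(OCC=C)c(OC)c(OC)cc2OC)[C@@H](C1)C(C)=C | intermediate
11 | (E)-1-[2-(allyloxy)-3,4,6-trimethoxybenzylidene]eudesm-11-en-4α-ol (trans-decalin, 4β-Me, 5α-H, 7β-isopropenyl, 10β-Me, aryl anti to C10) | C=C(C)[C@@H]1CC[C@]2(C)[C@@H](C1)[C@](C)(O)CC/C2=C\c1c(OCC=C)c(OC)c(OC)cc1OC | intermediate
12 | (E)-1-(2-hydroxy-3,4,6-trimethoxybenzylidene)eudesm-11-en-4α-ol (same decalin stereochemistry as 11) | C=C(C)[C@@H]1CC[C@]2(C)[C@@H](C1)[C@](C)(O)CC/C2=C\c1c(O)c(OC)c(OC)cc1OC | intermediate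
13 | 1-phenyl-1-(trimethylsiloxy)ethene | C=C(O[Si](C)(C)C)c1ccccc1 | starting material
14 | 6-[(4α-hydroxyeudesm-11-en-1β-yl)methylidene]-2,3,5-trimethoxycyclohexa-2,4-dien-1-one (ortho-quinone methide, exocyclic geometry not fixed) | C=C(C)[C@@H]1CC[C@]2(C)[C@@H](C1)[C@](C)(O)CC[C@H]2C=C1C(=O)C(OC)=C(OC)C=C1OC | intermediate
15 | (4'S)-4-(4α-hydroxyeudesm-11-en-1β-yl)-5,7,8-trimethoxy-2-phenyl-2-(trimethylsiloxy)chroman, both C2' epimers | C=C(C)[C@@H]1CC[C@]2(C)[C@@H](C1)[C@](C)(O)CC[C@H]2[C@@H]1CC(O[Si](C)(C)C)(c2ccccc2)Oc2c(OC)c(OC)cc(OC)c21 | intermediate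
16 | (4'R)-5,7,8-trimethoxy-2-phenyl-4-[(1S,4R,5R,7R,10S)-4-hydroxyeudesm-11-en-1-yl]-4H-chromene | C=C(C)[C@@H]1CC[C@]2(C)[C@@H](C1)[C@](C)(O)CC[C@H]2[C@@H]1C=C(c2ccccc2)Oc2c(OC)c(OC)cc(OC)c21 | target

Total step count: 9. Longest linear sequence: 7 steps (steps 1, 2, 3, 6, 7, 8, 9).

Steps most likely to fail

Step 9. The enol silane may be protonated and desilylated faster than 12 is C-protonated, the ortho-quinone methide may dimerise, or facial discrimination at C4' (or leakage through the C1 epimer) may be insufficient under acid. The fallback separates ortho-quinone methide formation, C–C bond formation and ring closure and runs the bond-forming event under basic conditions. Setting out from 12, p-toluenesulfinic acid (CH2Cl2, rt) should add across the styrene through the same C1 protonation to give the benzylic p-tolyl sulfone F1, a storable ortho-quinone methide precursor. PhC(OLi)=CH2 (2.2 equiv, from acetophenone and LiN(i-Pr)2, THF, −78 → 0 °C) should eliminate sulfinate and add to C4' under the same allylic-strain control to give the phenol ketone F2 (open form of the 2-hydroxychroman). PPTS, 4 Å MS, toluene, 60 °C should then close the pyran ring by cyclodehydration, returning at 16.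

Step 7. The isopropenyl group may attack the benzylic terminus of the allyl cation instead of its CH2 terminus, the tertiary C4 cation may lose a proton instead of being captured by water, or capture may occur from the β face. The fallback uses an initiator with a single electrophilic carbon and installs the C4 oxygen separately. Setting out from 9, MnO2 (CH2Cl2) should give the aryl vinyl ketone F3. Me2AlCl (CH2Cl2, −78 °C) should close ring A by enone-initiated cation–olefin cyclization ending in proton loss, and NaOMe equilibration of the C1–H next to the ketone should give the 1β-aroyl 3-ene F4. mCPBA (1 equiv, −20 °C) should epoxidise the trisubstituted ring alkene from the α face in preference to the isopropenyl group to give the 3α,4α-epoxide F5. LiAlH4 should open it at C3 and reduce the ketone to the 4α-hydroxy benzylic alcohol F6. Pd(PPh3)4/morpholine should then give the 2-hydroxybenzyl alcohol F7, which loses water under the acid of step 9 to the ortho-quinone methide 14 and so re-enters the route there.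

Step 4. Oxidation of the neopentyl-type vinyl group may be slow, and divalent palladium may instead trigger cyclisation or isomerisation of the 1,5-diene or give the aldehyde regioisomer. The fallback forms the C1–C4' bond directly on the alkene. Setting out from 5 and 4, nickel-catalysed three-component coupling of the monosubstituted alkene, the aldehyde and a silyl triflate (Ni(cod)2, EtOPPh2, Et3SiOTf, Et3N, toluene, rt) should join the internal vinyl carbon to the formyl carbon and give the triethylsilyl ether F8. TBAF (THF) then returns at 9, bypassing 6–8.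

Further compounds
F1 | step 9 | 1β-[(2-hydroxy-3,4,6-trimethoxyphenyl)(p-tolylsulfonyl)methyl]eudesm-11-en-4α-ol, both benzylic epimers | C=C(C)[C@@H]1CC[C@]2(C)[C@@H](C1)[C@](C)(O)CC[C@H]2C(c1c(O)c(OC)c(OC)cc1OC)S(=O)(=O)c1ccc(C)cc1
F2 | step 9 | (3S)-3-(4α-hydroxyeudesm-11-en-1β-yl)-3-(2-hydroxy-3,4,6-trimethoxyphenyl)-1-phenylpropan-1-one (C4' as in the target) | C=C(C)[C@@H]1CC[C@]2(C)[C@@H](C1)[C@](C)(O)CC[C@H]2[C@H](CC(=O)c1ccccc1)c1c(O)c(OC)c(OC)cc1OC
F3 | step 7 | 1-[2-(allyloxy)-3,4,6-trimethoxyphenyl]-2-[(1R,2S,4R)-1-methyl-2,4-di(prop-1-en-2-yl)cyclohexyl]prop-2-en-1-one | C=C(C)[C@@H]1CC[C@@](C)(C(=C)C(=O)c2c(OCC=C)c(OC)c(OC)cc2OC)[C@@H](C1)C(C)=C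
F4 | step 7 | 1β-[2-(allyloxy)-3,4,6-trimethoxybenzoyl]eudesma-3,11-diene | C=C(C)[C@@H]1CC[C@]2(C)[C@@H](C1)C(C)=CC[C@H]2C(=O)c1c(OCC=C)c(OC)c(OC)cc1OC
F5 | step 7 | 1β-[2-(allyloxy)-3,4,6-trimethoxybenzoyl]-3α,4α-epoxyeudesm-11-ene | C=C(C)[C@@H]1CC[C@]2(C)[C@@H](C1)[C@]1(C)O[C@@H]1C[C@H]2C(=O)c1c(OCC=C)c(OC)c(OC)cc1OC
F6 | step 7 | 1β-{[2-(allyloxy)-3,4,6-trimethoxyphenyl](hydroxy)methyl}eudesm-11-en-4α-ol, both carbinol epimers | C=C(C)[C@@H]1CC[C@]2(C)[C@@H](C1)[C@](C)(O)CC[C@H]2C(O)c1c(OCC=C)c(OC)c(OC)cc1OC
F7 | step 7 | 1β-[hydroxy(2-hydroxy-3,4,6-trimethoxyphenyl)methyl]eudesm-11-en-4α-ol, both carbinol epimers | C=C(C)[C@@H]1CC[C@]2(C)[C@@H](C1)[C@](C)(O)CC[C@H]2C(O)c1c(O)c(OC)c(OC)cc1OC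
F8 | step 4 | triethylsilyl ether of 9, both carbinol epimers | C=C(C)[C@@H]1CC[C@@](C)(C(=C)C(O[Si](CC)(CC)CC)c2c(OCC=C)c(OC)c(OC)cc2OC)[C@@H](C1)C(C)=C
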